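**Plan**

- Retrosynthesis: the phenol is masked as its MOM ether and a carboxyl is put back on ring B next to the styryl-bearing carbon; ring B is then opened at the bond between these two carbons to give the open-chain 3,5,7-triketo acid 13.
- The C9 chain is cut at C1–C2 (CO2), at C6–C7 (pentane-2,4-dione dianion plus Weinreb amide), at the aryl–vinyl bond (Heck) and at the aryl–geranyl bond (arylcopper plus geranyl bromide).
- Forward: ring A is prepared as a geranylated, MOM-protected bromoarene and the chain is joined to it by three C–C couplings. Ring B is the only ring formed and arises last by aldol closure and aromatisation; decarboxylation and MOM removal finish the route.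
- Enabling feature: ring B is a resorcinol with OH at C3 and C5 and the styryl group at C1. This meta pattern maps onto a polyketide chain: the two C–OH carbons are the C3 and C5 ketones, C1 is the enone carbonyl C7, and the ring CH next to it is C2, which carries the carboxyl that is later lost.
- Stereochemistry: there are no stereocentres. The (E) geranyl alkene comes unchanged from geranyl bromide, and the (E) stilbene alkene is set by the Heck reaction.

Key step: step 6

Remark: geranyl stands for (2E)-3,7-dimethylocta-2,6-dien-1-yl; polyketones 11 and 13 are drawn as keto forms although they are largely enolised, and acid 13 is taken on crude at once.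

**Route**

Step 1
Reactants: 1 4-bromo-2-iodophenol
Product: 2 4-bromo-2-iodo-1-(methoxymethoxy)benzene
Conditions: MOMCl, i-Pr2NEt, CH2Cl2, 0 °C to rt
Reagents that add atoms: chloromethyl methyl ether (MOMCl), COCCl
Why: O-alkylation of the phenol (Williamson type) with the very reactive α-chloro ether and a hindered amine base is routine for ortho-halophenols, and the MOM acetal should tolerate every organometallic and basic step that follows.

Step 2
Reactants: 2 4-bromo-2-iodo-1-(methoxymethoxy)benzene; 3 geranyl bromide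
Product: 6 4-bromo-2-geranyl-1-(methoxymethoxy)benzene, via aryllithium 4 (not isolated), via arylcopper 5 (not isolated)
Conditions: n-BuLi (1.05 equiv), THF, −78 °C; CuBr·SMe2 (1.1 equiv), −78 to −40 °C; then 3, −40 °C to rt
Reagents that add atoms: none
Why: Iodine–lithium exchange at −78 °C is much faster than bromine–lithium exchange and is helped by the ortho MOM oxygen, and the arylcopper formed by transmetalation should couple with the primary allylic bromide at its CH2 terminus (SN2-type allylic substitution), so the (E) geometry of geranyl bromide is carried over.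

Step 3
Reactants: 6 4-bromo-2-geranyl-1-(methoxymethoxy)benzene; 7 N-methoxy-N-methylprop-2-enamide
Product: 8 (2E)-3-[3-geranyl-4-(methoxymethoxy)phenyl]-N-methoxy-N-methylprop-2-enamide
Conditions: Pd(OAc)2 (5 mol %), P(o-tol)3 (10 mol %), Et3N, DMF, 100 °C
Reagents that add atoms: none
Why: Mizoroki–Heck reaction, in which zerovalent palladium formed in situ inserts into the aryl–Br bond, syn carbopalladation of the terminal acrylamide and syn β-hydride elimination give only the (E)-cinnamamide, and the trisubstituted geranyl alkenes are too hindered to insert.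

Step 4
Reactants: 8 (2E)-3-[3-geranyl-4-(methoxymethoxy)phenyl]-N-methoxy-N-methylprop-2-enamide; 9 pentane-2,4-dione
Product: 11 (7E)-8-[3-geranyl-4-(methoxymethoxy)phenyl]oct-7-ene-2,4,6-trione, via dilithium dienolate 10 (not isolated)
Conditions: 9 (2.2 equiv), LiN(i-Pr)2 (4.4 equiv), THF, −78 to 0 °C; then 8, −78 to 0 °C; cold 1 M HCl quench
Reagents that add atoms: none
Why: Claisen-type C-acylation of a β-diketone dianion at its terminal carbon, in which the Weinreb amide gives a chelated tetrahedral lithium adduct that holds until work-up, so the acidic triketone can neither quench unreacted dianion nor be acylated twice, and the hard terminal carbanion should attack the carbonyl carbon and not the β-carbon.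

Step 5
Reactants: 11 (7E)-8-[3-geranyl-4-(methoxymethoxy)phenyl]oct-7-ene-2,4,6-trione
Product: 13 (8E)-9-[3-geranyl-4-(methoxymethoxy)phenyl]-3,5,7-trioxonon-8-enoic acid, via trilithium trienolate 12 (not isolated)
Conditions: LiN(i-Pr)2 (3.5 equiv), THF, 0 °C; CO2 (g), −78 to 0 °C; cold 1 M HCl to pH 3, Et2O extraction, used at once
Reagents that add atoms: carbon dioxide, O=C=O
Why: Terminal carboxylation of a 1,3,5-triketone trianion, in which the third equivalent of amide base removes a methyl proton and this last-formed, most basic carbanion captures CO2, while the enolised C7 carbonyl keeps the styryl double bond from acting as a Michael acceptor.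

Step 6
Reactants: 13 (8E)-9-[3-geranyl-4-(methoxymethoxy)phenyl]-3,5,7-trioxonon-8-enoic acid
Product: 15 2-[(E)-2-[3-geranyl-4-(methoxymethoxy)phenyl]ethenyl]-4,6-dihydroxybenzoic acid, via aldol adduct 14 (not isolated)
Conditions: aq. K2CO3 (0.5 M, 3 equiv)/THF 1:1, rt, argon, dark; then 1 M HCl, 0 °C, to pH 3
Reagents that add atoms: none
Why: In carbonate solution 13 is the carboxylate of an enolised triketone; the small share of the C2=C3 enolate adds to the C7 ketone in an intramolecular aldol reaction to give carbinol 14, which loses water by E1cB elimination and tautomerises at the former C3 and C5 ketones to aromatic ring B. The closest known reaction type is the biomimetic aldol cyclisation of 3,5,7-triketo acids to β-resorcylic acids in aqueous base, the folding mode of stilbene synthase. Ring B closes in the 6-(enolendo)-exo-trig mode, the only enolate–carbonyl pairing in the chain that gives a six-membered ring. No stereocentre remains, because the carbinol carbon and the α-carbon of 14 both become sp2 on aromatisation, and the (E) alkene is not touched. The step needs aldol closure to win over Claisen or pyrone closure at C1 and over Michael or oxa-Michael addition to C9: C1 is a carboxylate and so no acceptor, C8 is vinylic and cannot enolise, and the conjugate adducts form reversibly while aromatisation does not.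

Step 7
Reactants: 15 2-[(E)-2-[3-geranyl-4-(methoxymethoxy)phenyl]ethenyl]-4,6-dihydroxybenzoic acid
Product: 16 5-[(E)-2-[3-geranyl-4-(methoxymethoxy)phenyl]ethenyl]benzene-1,3-diol
Conditions: DMF (degassed), 130 °C, argon, dark
Reagents that add atoms: none
Why: Thermal protodecarboxylation of a β-resorcylic acid, in which the ring carbon that carries CO2H is ortho and para to the two hydroxyls and is easily protonated before CO2 is lost, a reaction that runs near this temperature for 6-substituted 2,4-dihydroxybenzoic acids, geranylated ones included.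

Step 8
Reactants: 16 5-[(E)-2-[3-geranyl-4-(methoxymethoxy)phenyl]ethenyl]benzene-1,3-diol
Product: 17 5-[(E)-2-(3-geranyl-4-hydroxyphenyl)ethenyl]benzene-1,3-diol (target)
Conditions: TsOH·H2O (cat.), MeOH, rt, dark
Reagents that add atoms: none
Why: Acid-catalysed transacetalisation of the aryl MOM ether to methanol (acetal cleavage), which at room temperature with a catalytic sulfonic acid should be faster than protonation of the trisubstituted geranyl alkenes, as is usual for ortho-geranylated phenolic stilbenes.

**Compound list**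

1 | 4-bromo-2-iodophenol | Oc1ccc(Br)cc1I | starting material
2 | 4-bromo-2-iodo-1-(methoxymethoxy)benzene | COCOc1ccc(Br)cc1I | intermediate
3 | geranyl bromide, (2E)-1-bromo-3,7-dimethylocta-2,6-diene | CC(C)=CCC/C(C)=C/CBr | starting material
4 | [5-bromo-2-(methoxymethoxy)phenyl]lithium | COCOc1ccc(Br)cc1[Li] | intermediate
5 | [5-bromo-2-(methoxymethoxy)phenyl]copper | COCOc1ccc(Br)cc1[Cu] | intermediate
6 | 4-bromo-2-[(2E)-3,7-dimethylocta-2,6-dien-1-yl]-1-(methoxymethoxy)benzene | CC(C)=CCC/C(C)=C/Cc1cc(Br)ccc1OCOC | intermediate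
7 | N-methoxy-N-methylprop-2-enamide | C=CC(=O)N(C)OC | starting material
8 | (2E)-3-[3-[(2E)-3,7-dimethylocta-2,6-dien-1-yl]-4-(methoxymethoxy)phenyl]-N-methoxy-N-methylprop-2-enamide | CC(C)=CCC/C(C)=C/Cc1cc(/C=C/C(=O)N(C)OC)ccc1OCOC | intermediate
9 | pentane-2,4-dione | CC(=O)CC(C)=O | starting material
10 | dilithium dienolate (1,3-dianion) of pentane-2,4-dione | C=C(O[Li])C=C(C)O[Li] | intermediate
11 | (7E)-8-[3-[(2E)-3,7-dimethylocta-2,6-dien-1-yl]-4-(methoxymethoxy)phenyl]oct-7-ene-2,4,6-trione | CC(C)=CCC/C(C)=C/Cc1cc(/C=C/C(=O)CC(=O)CC(C)=O)ccc1OCOC | intermediate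
12 | trilithium trienolate (1,3,5-trianion) of triketone 11, enolate geometry undefined | CC(C)=CCC/C(C)=C/Cc1cc(/C=C/C(O[Li])=CC(O[Li])=CC(=C)O[Li])ccc1OCOC | intermediate
13 | (8E)-9-[3-[(2E)-3,7-dimethylocta-2,6-dien-1-yl]-4-(methoxymethoxy)phenyl]-3,5,7-trioxonon-8-enoic acid | CC(C)=CCC/C(C)=C/Cc1cc(/C=C/C(=O)CC(=O)CC(=O)CC(=O)O)ccc1OCOC | intermediate
14 | 2-[(E)-2-[3-geranyl-4-(methoxymethoxy)phenyl]ethenyl]-2-hydroxy-4,6-dioxocyclohexane-1-carboxylic acid, both transient stereocentres undefined | CC(C)=CCC/C(C)=C/Cc1cc(/C=C/C2(O)CC(=O)CC(=O)C2C(=O)O)ccc1OCOC | intermediate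
15 | 2-[(E)-2-[3-[(2E)-3,7-dimethylocta-2,6-dien-1-yl]-4-(methoxymethoxy)phenyl]ethenyl]-4,6-dihydroxybenzoic acid | CC(C)=CCC/C(C)=C/Cc1cc(/C=C/c2cc(O)cc(O)c2C(=O)O)ccc1OCOC | intermediate
16 | 5-[(E)-2-[3-[(2E)-3,7-dimethylocta-2,6-dien-1-yl]-4-(methoxymethoxy)phenyl]ethenyl]benzene-1,3-diol | CC(C)=CCC/C(C)=C/Cc1cc(/C=C/c2cc(O)cc(O)c2)ccc1OCOC | intermediate
17 | 5-[(E)-2-[3-[(2E)-3,7-dimethylocta-2,6-dien-1-yl]-4-hydroxyphenyl]ethenyl]benzene-1,3-diol | CC(C)=CCC/C(C)=C/Cc1cc(/C=C/c2cc(O)cc(O)c2)ccc1O | target

**Step count and risks**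

Total step count: 8. Longest linear sequence: 8 steps (1 to 17).

The three steps most likely to fail:

Step 5. The third deprotonation may stay incomplete, CO2 may be captured at an inner carbon, and the β-keto acid may lose CO2 again during acidic work-up. Fallback, setting out from 8 and returning at 15: the carboxyl carbon is brought in with the nucleophile. The trilithium trianion of commercial methyl 3,5-dioxohexanoate (LiN(i-Pr)2, 3 equiv, THF, 0 °C) should be acylated at its terminal carbon by Weinreb amide 8 to give methyl (8E)-9-[3-geranyl-4-(methoxymethoxy)phenyl]-3,5,7-trioxonon-8-enoate F1. Aldol closure of this triketo ester in buffered aqueous medium, where triketo esters prefer aldol over Claisen closure, should give methyl 2-[(E)-2-[3-geranyl-4-(methoxymethoxy)phenyl]ethenyl]-4,6-dihydroxybenzoate F2. Saponification (KOH, aq. MeOH, reflux) then gives acid 15.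

Step 6. The chain may rest in the reversible oxa-Michael closure of the C5 enol oxygen onto C9, or lose CO2 back to the triketone, before C2 attacks C7. Fallback, setting out from 8 and returning at 15: the same C2–C7 aldol is run with C1 masked in a dioxinone. Commercial 2,2,6-trimethyl-4H-1,3-dioxin-4-one is deprotonated with LiN(SiMe3)2 and C-acetylated with acetyl chloride to 2,2-dimethyl-6-(2-oxopropyl)-4H-1,3-dioxin-4-one F3. Its dianion (LiN(i-Pr)2, 2 equiv, THF, −78 °C) is acylated at the methyl terminus by 8 to give 6-[(5E)-6-[3-geranyl-4-(methoxymethoxy)phenyl]-2,4-dioxohex-5-en-1-yl]-2,2-dimethyl-4H-1,3-dioxin-4-one F4. Et3N in CH2Cl2 at rt should bring about aldol closure and aromatisation to 5-[(E)-2-[3-geranyl-4-(methoxymethoxy)phenyl]ethenyl]-7-hydroxy-2,2-dimethyl-4H-1,3-benzodioxin-4-one F5. Hydrolysis of the acetonide (aq. KOH, THF, 60 °C) then gives 15.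

Step 4. The dianion may add to the β-carbon of the unsaturated amide, or proton transfer may stall the acylation. Fallback, setting out from 8 and returning at 11: acylation is replaced by aldol addition and oxidation. Reduction of 8 with i-Bu2AlH (THF, −78 °C) gives (2E)-3-[3-geranyl-4-(methoxymethoxy)phenyl]prop-2-enal F6. Dienolate 10 should add 1,2 to this aldehyde to give racemic (7E)-8-[3-geranyl-4-(methoxymethoxy)phenyl]-6-hydroxyoct-7-ene-2,4-dione F7. Oxidation of the allylic alcohol with MnO2 (CH2Cl2, rt) then gives triketone 11.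

**Further compounds**

F1 | step 5 | methyl (8E)-9-[3-[(2E)-3,7-dimethylocta-2,6-dien-1-yl]-4-(methoxymethoxy)phenyl]-3,5,7-trioxonon-8-enoate | CC(C)=CCC/C(C)=C/Cc1cc(/C=C/C(=O)CC(=O)CC(=O)CC(=O)OC)ccc1OCOC
F2 | step 5 | methyl 2-[(E)-2-[3-[(2E)-3,7-dimethylocta-2,6-dien-1-yl]-4-(methoxymethoxy)phenyl]ethenyl]-4,6-dihydroxybenzoate | CC(C)=CCC/C(C)=C/Cc1cc(/C=C/c2cc(O)cc(O)c2C(=O)OC)ccc1OCOC
F3 | step 6 | 2,2-dimethyl-6-(2-oxopropyl)-4H-1,3-dioxin-4-one | CC(=O)CC1=CC(=O)OC(C)(C)O1
F4 | step 6 | 6-[(5E)-6-[3-[(2E)-3,7-dimethylocta-2,6-dien-1-yl]-4-(methoxymethoxy)phenyl]-2,4-dioxohex-5-en-1-yl]-2,2-dimethyl-4H-1,3-dioxin-4-one | CC(C)=CCC/C(C)=C/Cc1cc(/C=C/C(=O)CC(=O)CC2=CC(=O)OC(C)(C)O2)ccc1OCOC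
F5 | step 6 | 5-[(E)-2-[3-[(2E)-3,7-dimethylocta-2,6-dien-1-yl]-4-(methoxymethoxy)phenyl]ethenyl]-7-hydroxy-2,2-dimethyl-4H-1,3-benzodioxin-4-one | CC(C)=CCC/C(C)=C/Cc1cc(/C=C/c2cc(O)cc3OC(C)(C)OC(=O)c23)ccc1OCOC
F6 | step 4 | (2E)-3-[3-[(2E)-3,7-dimethylocta-2,6-dien-1-yl]-4-(methoxymethoxy)phenyl]prop-2-enal | CC(C)=CCC/C(C)=C/Cc1cc(/C=C/C=O)ccc1OCOC
F7 | step 4 | (7E)-8-[3-[(2E)-3,7-dimethylocta-2,6-dien-1-yl]-4-(methoxymethoxy)phenyl]-6-hydroxyoct-7-ene-2,4-dione, racemic | CC(C)=CCC/C(C)=C/Cc1cc(/C=C/C(O)CC(=O)CC(C)=O)ccc1OCOC
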